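The pyrrole ring is disconnected at N1–C5 and C2–C3. N1, C2 and the formyl carbon are supplied by glycine ethyl ester; C3, C4, C5 and the nonadecatrienyl chain by a linear C22 β-keto ester whose Z alkenes are bought with linolenyl alcohol. In one operation the amine condenses with the ketone and ethoxide closes the ring by Dieckmann attack of the glycinate carbon on the ester, giving a 3-hydroxypyrrole-2-carboxylate. The feature exploited is the 2,5-disubstituted pyrrole ring, with a carbonyl carbon on C2 and an unbranched chain on C5, which maps onto an α-amino ester and a 1,3-dicarbonyl unit. The surplus C3 oxygen is then removed and the ester adjusted to the aldehyde.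

Key step: step 3

Remark: every operation on the skipped triene is assumed to be run under argon in degassed solvents with a trace of BHT, because the doubly allylic CH2 groups autoxidize readily.

Step 1
Reactants: 1 (9Z,12Z,15Z)-octadeca-9,12,15-trien-1-ol (linolenyl alcohol)
Product: 2 (9Z,12Z,15Z)-1-bromooctadeca-9,12,15-triene
Conditions: CBr4, PPh3, CH2Cl2, 0 °C → rt
Reagents that add atoms: tetrabromomethane, BrC(Br)(Br)Br
Why: Appel reaction, in which PPh3 and CBr4 turn the primary alcohol into an alkoxyphosphonium ion that bromide displaces by SN2 under neutral conditions, so the three Z alkenes and their doubly allylic CH2 groups are not touched.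

Step 2
Reactants: 3 ethyl acetoacetate; 2 (9Z,12Z,15Z)-1-bromooctadeca-9,12,15-triene
Product: 5 ethyl (13Z,16Z,19Z)-3-oxodocosa-13,16,19-trienoate, via acetoacetate dianion 4 (not isolated)
Conditions: NaH, THF, 0 °C; n-BuLi, 0 °C; then 2, 0 °C → rt; 1 M HCl
Reagents that add atoms: none
Why: Dianion γ-alkylation of a β-keto ester, in which successive deprotonation of 3 at C2 (NaH) and C4 (n-BuLi) gives 4, whose terminal carbanion is the more reactive site and displaces the primary bromide by SN2, adding the one CH2 needed to place nine CH2 groups between the first alkene and the ketone.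

Step 3
Reactants: 5 ethyl (13Z,16Z,19Z)-3-oxodocosa-13,16,19-trienoate; 6 glycine ethyl ester hydrochloride
Product: 9 ethyl 3-hydroxy-5-[(10Z,13Z,16Z)-nonadeca-10,13,16-trien-1-yl]-1H-pyrrole-2-carboxylate, via glycine ethyl ester 7 (not isolated), via enamino diester 8 (not isolated)
Conditions: Et3N, 3 Å MS, EtOH, rt; then NaOEt, EtOH, rt → 50 °C; AcOH
Reagents that add atoms: none
Why: Et3N releases the free amine 7, which adds to the ketone of 5 and loses water to give the hydrogen-bonded Z enamino diester 8 (N1–C5 bond); ethoxide then forms the glycinate carbanion, which adds to the ester carbonyl that was C1 of 5, ethoxide leaves, and the 3-oxo-2,3-dihydropyrrole enolizes to the aromatic 3-hydroxypyrrole, held as its sodium salt until acetic acid is added (C2–C3 bond). The closest known reaction type is the Dieckmann (intramolecular Claisen) closure of N-(2-alkoxycarbonylvinyl)glycinates to 3-hydroxypyrrole-2-carboxylates. The pyrrole ring closes in the 5-exo-trig mode, more exactly 5-(enolexo)-exo-trig, which is favored, whereas the rival closure of the enamine carbon C4 onto the glycine ester would be 5-(enolendo)-exo-trig and is stereoelectronically disfavored. No stereocenter is formed, and the three Z alkenes persist because ethoxide in ethanol at or below 50 °C cannot remove a doubly allylic proton. The step needs the amine to attack the ketone and not the ester of 5, which the higher electrophilicity of the ketone and the stability of the chelated vinylogous carbamate secure, and it needs the Z enamine geometry, which the N–H···O=C hydrogen bond supplies and which puts the ester carbonyl next to the glycinate carbon. Ethyl esters on both partners matched to ethoxide make ester exchange invisible, the sieves take up the water of condensation before base is added, and aromatization to the enolate makes the closure irreversible.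

Step 4
Reactants: 9 ethyl 3-hydroxy-5-[(10Z,13Z,16Z)-nonadeca-10,13,16-trien-1-yl]-1H-pyrrole-2-carboxylate
Product: 10 ethyl 5-[(10Z,13Z,16Z)-nonadeca-10,13,16-trien-1-yl]-3-{[(trifluoromethyl)sulfonyl]oxy}-1H-pyrrole-2-carboxylate
Conditions: PhNTf2, Et3N, CH2Cl2, 0 °C → rt
Reagents that add atoms: N-phenylbis(trifluoromethanesulfonimide), O=S(=O)(N(c1ccccc1)S(=O)(=O)C(F)(F)F)C(F)(F)F
Why: Aryl triflate formation from an enol-like hydroxyl, in which Et3N deprotonates the acidic 3-OH and the oxyanion attacks the mild triflyl donor PhNTf2, which leaves the weakly nucleophilic pyrrole N–H, C4 and the alkenes alone.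

Step 5
Reactants: 10 ethyl 5-[(10Z,13Z,16Z)-nonadeca-10,13,16-trien-1-yl]-3-{[(trifluoromethyl)sulfonyl]oxy}-1H-pyrrole-2-carboxylate
Product: 11 ethyl 5-[(10Z,13Z,16Z)-nonadeca-10,13,16-trien-1-yl]-1H-pyrrole-2-carboxylate
Conditions: Pd(OAc)2 (5 mol %), PPh3 (10 mol %), HCO2H, Et3N, DMF, 60 °C
Reagents that add atoms: none
Why: Palladium-catalyzed formate reduction of an aryl triflate, in which zerovalent palladium formed from Pd(OAc)2 and PPh3 inserts into the C3–O bond activated by the neighboring ester, formate displaces triflate and loses CO2, and the aryl palladium hydride reductively eliminates the C3–H bond faster than it can engage the remote alkenes.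

Step 6
Reactants: 11 ethyl 5-[(10Z,13Z,16Z)-nonadeca-10,13,16-trien-1-yl]-1H-pyrrole-2-carboxylate
Product: 12 {5-[(10Z,13Z,16Z)-nonadeca-10,13,16-trien-1-yl]-1H-pyrrol-2-yl}methanol
Conditions: LiAlH4, THF, −10 → 0 °C; H2O, aq. NaOH; crude product used at once
Reagents that add atoms: none
Why: Hydride reduction of an ester to a primary alcohol, in which LiAlH4 removes the N–H proton and then reduces the ester, while holding the mixture at or below 0 °C and working up under basic conditions keeps the aluminate from ionizing to an azafulvene, the path to a 2-methylpyrrole.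

Step 7
Reactants: 12 {5-[(10Z,13Z,16Z)-nonadeca-10,13,16-trien-1-yl]-1H-pyrrol-2-yl}methanol
Product: 13 5-[(10Z,13Z,16Z)-nonadeca-10,13,16-trien-1-yl]-1H-pyrrole-2-carbaldehyde (Mycalazal 20)
Conditions: activated MnO2, CH2Cl2, rt
Reagents that add atoms: none
Why: MnO2 oxidation of an activated (pyrrol-2-yl, benzylic-type) carbinol, which should stop at the aldehyde because the product is a vinylogous formamide that resists overoxidation, and which does not attack unactivated C–H bonds or the Z alkenes.

Compound list
1 | (9Z,12Z,15Z)-octadeca-9,12,15-trien-1-ol (linolenyl alcohol) | CC/C=C\C/C=C\C/C=C\CCCCCCCCO | starting material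
2 | (9Z,12Z,15Z)-1-bromooctadeca-9,12,15-triene (linolenyl bromide) | CC/C=C\C/C=C\C/C=C\CCCCCCCCBr | intermediate
3 | ethyl acetoacetate (ethyl 3-oxobutanoate) | CCOC(=O)CC(C)=O | starting material
4 | acetoacetate dianion (sodium lithium salt of ethyl 3-oxobutanoate deprotonated at C2 and C4; formed in the flask) | [Na+].[Li+].[CH2-]C(=O)[CH-]C(=O)OCC | intermediate
5 | ethyl (13Z,16Z,19Z)-3-oxodocosa-13,16,19-trienoate | CC/C=C\C/C=C\C/C=C\CCCCCCCCCC(=O)CC(=O)OCC | intermediate
6 | glycine ethyl ester hydrochloride | Cl.NCC(=O)OCC | starting material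
7 | glycine ethyl ester (free base; formed in the flask) | NCC(=O)OCC | intermediate
8 | ethyl (2Z,13Z,16Z,19Z)-3-[(2-ethoxy-2-oxoethyl)amino]docosa-2,13,16,19-tetraenoate (enamino diester; formed in the flask) | CC/C=C\C/C=C\C/C=C\CCCCCCCCC/C(NCC(=O)OCC)=C/C(=O)OCC | intermediate
9 | ethyl 3-hydroxy-5-[(10Z,13Z,16Z)-nonadeca-10,13,16-trien-1-yl]-1H-pyrrole-2-carboxylate | CC/C=C\C/C=C\C/C=C\CCCCCCCCCc1cc(O)c(C(=O)OCC)[nH]1 | intermediate
10 | ethyl 5-[(10Z,13Z,16Z)-nonadeca-10,13,16-trien-1-yl]-3-{[(trifluoromethyl)sulfonyl]oxy}-1H-pyrrole-2-carboxylate | CC/C=C\C/C=C\C/C=C\CCCCCCCCCc1cc(OS(=O)(=O)C(F)(F)F)c(C(=O)OCC)[nH]1 | intermediate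
11 | ethyl 5-[(10Z,13Z,16Z)-nonadeca-10,13,16-trien-1-yl]-1H-pyrrole-2-carboxylate | CC/C=C\C/C=C\C/C=C\CCCCCCCCCc1ccc(C(=O)OCC)[nH]1 | intermediate
12 | {5-[(10Z,13Z,16Z)-nonadeca-10,13,16-trien-1-yl]-1H-pyrrol-2-yl}methanol | CC/C=C\C/C=C\C/C=C\CCCCCCCCCc1ccc(CO)[nH]1 | intermediate
13 | 5-[(10Z,13Z,16Z)-nonadeca-10,13,16-trien-1-yl]-1H-pyrrole-2-carbaldehyde (Mycalazal 20) | CC/C=C\C/C=C\C/C=C\CCCCCCCCCc1ccc(C=O)[nH]1 | target

Total step count: 7. Longest linear sequence: 7 steps, from 1 through 2, 5, 9, 10, 11 and 12 to 13.

Steps most likely to fail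

Step 3 (key step). Deprotonation of the enamine N–H by ethoxide may deactivate the conjugated ester so that ring closure stalls. Closure may also drift toward attack of the enamine carbon on the glycine ester, and the electron-rich hydroxypyrrole may oxidize in air during work-up. The fallback sets out from 5. Condensation with diethyl aminomalonate hydrochloride (Et3N, 3 Å MS, EtOH, rt) should give diethyl 2-{[(2Z,13Z,16Z,19Z)-1-ethoxy-1-oxodocosa-2,13,16,19-tetraen-3-yl]amino}propanedioate F1. Its malonate C–H is far more acidic than the N–H, so NaOEt in EtOH should form the C2 carbanion cleanly. Dieckmann closure then gives diethyl 5-[(10Z,13Z,16Z)-nonadeca-10,13,16-trien-1-yl]-3-oxo-1,3-dihydro-2H-pyrrole-2,2-dicarboxylate F2. This cannot enolize, so ethoxide cleaves one ester group as diethyl carbonate and the ring aromatizes to 9, where the route is rejoined. The reaction type is the aminomalonate variant of Knorr-type pyrrole closures, in which one ester group is shed during aromatization.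

Step 5. Palladium hydride species may move the skipped Z alkenes into conjugation, or S–O cleavage may return the hydroxypyrrole instead of C–O insertion. The fallback sets out from 10. Miyaura borylation (B2pin2, PdCl2(dppf) with dppf = 1,1'-bis(diphenylphosphino)ferrocene, KOAc, dioxane, 80 °C), which involves no hydride donor, should give ethyl 5-[(10Z,13Z,16Z)-nonadeca-10,13,16-trien-1-yl]-3-(4,4,5,5-tetramethyl-1,3,2-dioxaborolan-2-yl)-1H-pyrrole-2-carboxylate F3. Protodeboronation of this electron-rich heteroaryl boronate (AcOH, aqueous dioxane, 60 °C) should then deliver 11, where the route is rejoined.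

Step 6. The aluminate of the carbinol may lose its oxygen through an azafulvene and be reduced further to the 2-methylpyrrole, and the carbinol may self-condense on contact with acid or silica. The fallback sets out from 11. Saponification (LiOH, THF/MeOH/H2O, 50 °C) should give 5-[(10Z,13Z,16Z)-nonadeca-10,13,16-trien-1-yl]-1H-pyrrole-2-carboxylic acid F4. Protodecarboxylation (TFA, CH2Cl2, 0 °C → rt, short contact) should give 2-[(10Z,13Z,16Z)-nonadeca-10,13,16-trien-1-yl]-1H-pyrrole F5. Vilsmeier–Haack formylation (POCl3, DMF, ClCH2CH2Cl, 0 °C → rt; aq. NaOAc) at the only free α-position should then give 13 directly, bypassing 12 and step 7. In this variant the formyl carbon comes from DMF.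

Further compounds
F1 | step 3 | diethyl 2-{[(2Z,13Z,16Z,19Z)-1-ethoxy-1-oxodocosa-2,13,16,19-tetraen-3-yl]amino}propanedioate | CC/C=C\C/C=C\C/C=C\CCCCCCCCC/C(NC(C(=O)OCC)C(=O)OCC)=C/C(=O)OCC
F2 | step 3 | diethyl 5-[(10Z,13Z,16Z)-nonadeca-10,13,16-trien-1-yl]-3-oxo-1,3-dihydro-2H-pyrrole-2,2-dicarboxylate | CC/C=C\C/C=C\C/C=C\CCCCCCCCCC1=CC(=O)C(C(=O)OCC)(C(=O)OCC)N1
F3 | step 5 | ethyl 5-[(10Z,13Z,16Z)-nonadeca-10,13,16-trien-1-yl]-3-(4,4,5,5-tetramethyl-1,3,2-dioxaborolan-2-yl)-1H-pyrrole-2-carboxylate | CC/C=C\C/C=C\C/C=C\CCCCCCCCCc1cc(B2OC(C)(C)C(C)(C)O2)c(C(=O)OCC)[nH]1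
F4 | step 6 | 5-[(10Z,13Z,16Z)-nonadeca-10,13,16-trien-1-yl]-1H-pyrrole-2-carboxylic acid | CC/C=C\C/C=C\C/C=C\CCCCCCCCCc1ccc(C(=O)O)[nH]1
F5 | step 6 | 2-[(10Z,13Z,16Z)-nonadeca-10,13,16-trien-1-yl]-1H-pyrrole | CC/C=C\C/C=C\C/C=C\CCCCCCCCCc1ccc[nH]1
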